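**Plan**

- Retrosynthesis: the spiro carbon of ring A is cut at its two C–O bonds (ester oxygen, then bridgehead ether oxygen), giving a cage acid and a prenylated pyrano-hydroxyquinone. In the cage, the tetrahydrofuran C–O bond and the prenyl C–C bond at the quaternary carbon are cut, then the two C–C bonds joining the alkene bridge to the bridgeheads.
- Enabling feature: the CH=C(C=O) bridge of the bicyclo[2.2.2]octenone joins the carbinol bridgehead (CH end) to the ketal-oxygen bridgehead (acyl-bearing end), just as a propiolate spans the two termini of a cyclohexa-1,3-diene that carries oxygen on both termini.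
- Forward: a 4-substituted cyclohexanone is desymmetrised and oxidised to a 1-alkoxy-3,4-bis(silyloxy)cyclohexa-1,3-diene; [4+2] with methyl propiolate closes the bicycle. Prenylation, then bromination/etherification, closes the tetrahydrofuran; the acid is esterified with the separately made chromenequinone and the 1,3-dioxin-4-one spiro ring closes last.
- Stereochemistry: a chiral lithium amide sets the CH(CMe2O) centre; cycloaddition anti to that group fixes both bridgeheads; the ether tether fixes the quaternary carbon; the spiro carbon and the neighbouring CH(prenyl) are set in the reversible final ring closure.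

Key step: step 10

Remark: the (S,S)-amide is assumed to give the (R)-enol silane by analogy with 4-tert-butylcyclohexanone (if the sense is the reverse, the (R,R)-amide is used). Centres that are destroyed in the following step (C3 of 8, the carbinol carbon of 12 and 13) are carried as mixtures and left open in the SMILES. For the cage compounds the absolute configuration is that of the SMILES; names give the relative arrangement.

**Route**

Step 1
Reactants: 1 ethyl 1,4-dioxaspiro[4.5]decane-8-carboxylate
Product: 3 4-(2-hydroxypropan-2-yl)cyclohexan-1-one, via ketal alcohol 2 (not isolated)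
Conditions: MeMgBr (3 equiv), THF, 0 °C → rt; then 2 M HCl, rt
Reagents that add atoms: methylmagnesium bromide, C[Mg]Br; water, O
Why: Double Grignard addition to the ester gives the tertiary carbinol and the acidic quench hydrolyses the dioxolane, leaving a symmetric 4-substituted cyclohexanone with no stereocentre.

Step 2
Reactants: 3 4-(2-hydroxypropan-2-yl)cyclohexan-1-one
Product: 4 4-[2-(triethylsilyloxy)propan-2-yl]cyclohexan-1-one
Conditions: TESOTf, 2,6-lutidine, CH2Cl2, −78 → 0 °C
Reagents that add atoms: triethylsilyl trifluoromethanesulfonate, CC[Si](CC)(CC)OS(=O)(=O)C(F)(F)F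
Why: Silyl triflate silylation of the hindered tertiary alcohol (silyl ether protection) masks the hydroxyl for the base chemistry ahead and supplies the bulk later used for facial control.

Step 3
Reactants: 4 4-[2-(triethylsilyloxy)propan-2-yl]cyclohexan-1-one
Product: 5 (4R)-4-[2-(triethylsilyloxy)propan-2-yl]-1-(trimethylsilyloxy)cyclohex-1-ene
Conditions: (S,S)-bis(1-phenylethyl)amine, n-BuLi, THF, −78 °C; TMSCl, then 4, −100 → −78 °C
Reagents that add atoms: chlorotrimethylsilane, C[Si](C)(C)Cl
Why: Enantiotopic-proton-selective deprotonation of the prochiral ketone by the chiral lithium amide with internal silyl chloride quench (asymmetric desymmetrising enolisation) sets the one stereocentre that the ring carries into the cage.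

Step 4
Reactants: 5 (4R)-4-[2-(triethylsilyloxy)propan-2-yl]-1-(trimethylsilyloxy)cyclohex-1-ene
Product: 6 (4R)-4-[2-(triethylsilyloxy)propan-2-yl]cyclohex-2-en-1-one
Conditions: Pd(OAc)2 (1 equiv), MeCN, rt
Reagents that add atoms: none
Why: Saegusa–Ito oxidation, in which the divalent palladium enolate formed from the enol silane undergoes beta-hydride elimination, gives the enone on the side fixed in step 3 without touching the gamma stereocentre.

Step 5
Reactants: 6 (4R)-4-[2-(triethylsilyloxy)propan-2-yl]cyclohex-2-en-1-one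
Product: 7 (3R,4S)-3-(phenylsulfanyl)-4-[2-(triethylsilyloxy)propan-2-yl]cyclohexan-1-one
Conditions: PhSH (1.0 equiv), Et3N (cat.), CH2Cl2, 0 °C → rt
Reagents that add atoms: benzenethiol, Sc1ccccc1
Why: Base-catalysed thia-Michael addition places sulfur on the beta carbon trans to the neighbouring silyloxy-isopropyl group, and this sulfide centre is removed again in step 6.

Step 6
Reactants: 7 (3R,4S)-3-(phenylsulfanyl)-4-[2-(triethylsilyloxy)propan-2-yl]cyclohexan-1-one
Product: 9 (4S)-3-(phenylsulfanyl)-4-[2-(triethylsilyloxy)propan-2-yl]cyclohex-2-en-1-one, via alpha-chloro sulfide 8 (not isolated)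
Conditions: N-chlorosuccinimide, CH2Cl2, 0 °C → rt; then Et3N
Reagents that add atoms: none
Why: Chlorination alpha to sulfur and loss of HCl toward the acidic ketone alpha position (Pummerer-type oxidative dehydrogenation of a beta-thio ketone) raises the beta carbon to the vinylogous thioester level while the carbonyl stays at the position remote from the substituent.

Step 7
Reactants: 9 (4S)-3-(phenylsulfanyl)-4-[2-(triethylsilyloxy)propan-2-yl]cyclohex-2-en-1-one; 10 4-methoxybenzyl alcohol
Product: 11 (4R)-3-[(4-methoxybenzyl)oxy]-4-[2-(triethylsilyloxy)propan-2-yl]cyclohex-2-en-1-one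
Conditions: NaH, 4-methoxybenzyl alcohol, THF, 0 °C → rt
Reagents that add atoms: none
Why: Addition–elimination of the alkoxide at the beta carbon (nucleophilic vinylic substitution) exchanges thiolate for the benzyloxy group and gives the vinylogous ester regioisomer that O-alkylation of the 1,3-dione would not favour, while allylic 1,2-strain holds the gamma C–H out of alignment with the enone and so protects the stereocentre.

Step 8
Reactants: 11 (4R)-3-[(4-methoxybenzyl)oxy]-4-[2-(triethylsilyloxy)propan-2-yl]cyclohex-2-en-1-one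
Product: 13 (4R)-6-(tert-butyldimethylsilyloxy)-3-[(4-methoxybenzyl)oxy]-4-[2-(triethylsilyloxy)propan-2-yl]cyclohex-2-en-1-one, via potassium alkoxide 12 (not isolated)
Conditions: KN(SiMe3)2, THF, −78 °C; 2-(phenylsulfonyl)-3-phenyloxaziridine, −78 °C; TBSCl, −78 → 0 °C
Reagents that add atoms: 2-(phenylsulfonyl)-3-phenyloxaziridine, O=S(=O)(c1ccccc1)N1OC1c1ccccc1; tert-butyldimethylsilyl chloride, CC(C)(C)[Si](C)(C)Cl
Why: Kinetic alpha'-enolisation of the vinylogous ester, oxygen transfer from the N-sulfonyloxaziridine (enolate hydroxylation) and silylation of the resulting alkoxide in the same flask install the future carbinol-bridgehead oxygen, the new centre being an inconsequential mixture that becomes trigonal in step 9.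

Step 9
Reactants: 13 (4R)-6-(tert-butyldimethylsilyloxy)-3-[(4-methoxybenzyl)oxy]-4-[2-(triethylsilyloxy)propan-2-yl]cyclohex-2-en-1-one
Product: 14 (5R)-1-(tert-butyldimethylsilyloxy)-4-[(4-methoxybenzyl)oxy]-5-[2-(triethylsilyloxy)propan-2-yl]-2-(trimethylsilyloxy)cyclohexa-1,3-diene
Conditions: LiN(iPr)2, TMSCl (internal quench), THF, −78 °C; Et3N, pentane, filtration
Reagents that add atoms: chlorotrimethylsilane, C[Si](C)(C)Cl
Why: Kinetic deprotonation at the alpha' carbon with immediate O-silylation (cross-conjugated silyl dienol ether formation) gives the ring diene before the silyloxy enolate can exchange silyl groups and without touching the hindered gamma C–H.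

Step 10
Reactants: 14 (5R)-1-(tert-butyldimethylsilyloxy)-4-[(4-methoxybenzyl)oxy]-5-[2-(triethylsilyloxy)propan-2-yl]-2-(trimethylsilyloxy)cyclohexa-1,3-diene; 15 methyl propiolate
Product: 17 methyl 4-(tert-butyldimethylsilyloxy)-1-[(4-methoxybenzyl)oxy]-5-oxo-7-[2-(triethylsilyloxy)propan-2-yl]bicyclo[2.2.2]oct-2-ene-2-carboxylate, via silyl enol ether cycloadduct 16 (not isolated)
Conditions: methyl propiolate (3 equiv), toluene, 25 → 40 °C, dark; then AcOH/THF/H2O, 0 °C
Reagents that add atoms: none
Why: This is a thermal normal-demand [4+2] cycloaddition, the ring-diene counterpart of the known Diels–Alder reactions of 1-alkoxy-3-silyloxy dienes and 1-alkoxycyclohexa-1,3-dienes with propiolates. Bond formation is concerted but asynchronous: the silyloxy terminus C1 bonds first to the propiolate beta carbon and the alkoxy terminus C4 then bonds to the ester-bearing carbon, both suprafacially on the diene, so the new six-membered ring and with it the bicyclo[2.2.2]octadiene close in one step. Regiochemistry rests on the 2-trimethylsilyloxy and 4-alkoxy donors, which reinforce each other and outweigh the weaker silyloxy donor on C1, so the ester ends next to the alkoxy bridgehead. Both bridgehead stereocentres are set by the existing C5 centre: allylic strain holds the silyloxy-isopropyl group pseudo-axial, the alkyne adds to the opposite face, and the group therefore ends on the side of the enol ether (later ketone) bridge. The reaction is kept near room temperature and the trimethylsilyl enol ether is hydrolysed in the work-up, because the doubly unsaturated adduct could otherwise lose its saturated bridge by retro-Diels–Alder aromatisation; the mild acid should spare the other silyl ethers and the benzyl ether.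

Step 11
Reactants: 17 methyl 4-(tert-butyldimethylsilyloxy)-1-[(4-methoxybenzyl)oxy]-5-oxo-7-[2-(triethylsilyloxy)propan-2-yl]bicyclo[2.2.2]oct-2-ene-2-carboxylate; 18 prenyl bromide
Product: 19 methyl 4-(tert-butyldimethylsilyloxy)-1-[(4-methoxybenzyl)oxy]-6-(3-methylbut-2-en-1-yl)-5-oxo-7-[2-(triethylsilyloxy)propan-2-yl]bicyclo[2.2.2]oct-2-ene-2-carboxylate
Conditions: KN(SiMe3)2, THF, −78 °C; prenyl bromide, −78 → −20 °C
Reagents that add atoms: none
Why: Enolate alkylation at the only enolisable carbon of the ketone (SN2 on the allylic bromide) occurs on the face of the alkene bridge, away from the silyloxy-isopropyl group, and is done now because the carbon can no longer become trigonal once the ether ring is closed.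

Step 12
Reactants: 19 methyl 4-(tert-butyldimethylsilyloxy)-1-[(4-methoxybenzyl)oxy]-6-(3-methylbut-2-en-1-yl)-5-oxo-7-[2-(triethylsilyloxy)propan-2-yl]bicyclo[2.2.2]oct-2-ene-2-carboxylate
Product: 20 methyl 4-(tert-butyldimethylsilyloxy)-7-(2-hydroxypropan-2-yl)-1-[(4-methoxybenzyl)oxy]-6-(3-methylbut-2-en-1-yl)-5-oxobicyclo[2.2.2]oct-2-ene-2-carboxylate
Conditions: HF·pyridine, pyridine, THF, 0 °C
Reagents that add atoms: none
Why: Buffered HF·pyridine should cleave the tertiary triethylsilyl ether selectively (selective desilylation) while the far more hindered bridgehead tert-butyldimethylsilyl ether stays in place.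

Step 13
Reactants: 20 methyl 4-(tert-butyldimethylsilyloxy)-7-(2-hydroxypropan-2-yl)-1-[(4-methoxybenzyl)oxy]-6-(3-methylbut-2-en-1-yl)-5-oxobicyclo[2.2.2]oct-2-ene-2-carboxylate
Product: 22 methyl 1-(tert-butyldimethylsilyloxy)-7-[(4-methoxybenzyl)oxy]-5,5-dimethyl-3-(3-methylbut-2-en-1-yl)-2-oxo-4-oxatricyclo[4.3.1.0(3,7)]dec-8-ene-8-carboxylate, via bromo alkoxide 21 (not isolated)
Conditions: KN(SiMe3)2 (2.1 equiv), THF, −78 → −30 °C; N-bromosuccinimide, −78 → 0 °C
Reagents that add atoms: none
Why: The neighbouring potassium alkoxide relays the hindered alpha proton to give the tetrasubstituted enolate, which is brominated on the alkene-bridge face, and the alkoxide then displaces the ketone-activated bromide from the opposite face (intramolecular Williamson etherification, 5-exo-tet with inversion), so the tether fixes oxygen toward the saturated bridge and prenyl toward the alkene bridge at the new quaternary centre.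

Step 14
Reactants: 22 methyl 1-(tert-butyldimethylsilyloxy)-7-[(4-methoxybenzyl)oxy]-5,5-dimethyl-3-(3-methylbut-2-en-1-yl)-2-oxo-4-oxatricyclo[4.3.1.0(3,7)]dec-8-ene-8-carboxylate
Product: 23 1-(tert-butyldimethylsilyloxy)-7-[(4-methoxybenzyl)oxy]-5,5-dimethyl-3-(3-methylbut-2-en-1-yl)-2-oxo-4-oxatricyclo[4.3.1.0(3,7)]dec-8-ene-8-carboxylic acid
Conditions: LiOH, THF/MeOH/H2O, rt; then dilute HCl to pH 4
Reagents that add atoms: lithium hydroxide, [Li+].[OH-]
Why: Saponification of the methyl ester is run at this point because the ketone has no alpha hydrogen left and both bridgehead oxygens are still protected, so neither epimerisation nor retro-aldol opening is possible.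

Step 15
Reactants: 24 2,6-dimethoxy-1,4-benzoquinone
Product: 25 2-hydroxy-6-methoxy-1,4-benzoquinone
Conditions: NaOH (1.1 equiv), H2O/THF, 0 °C → rt; then 1 M HCl
Reagents that add atoms: sodium hydroxide, [Na+].[OH-]
Why: Hydrolysis of one vinylogous ester by addition–elimination of hydroxide should stop after the first methoxy group because the hydroxyquinone anion formed is deactivated toward a second attack.

Step 16
Reactants: 25 2-hydroxy-6-methoxy-1,4-benzoquinone; 26 3-methylbut-2-enal
Product: 28 7-methoxy-2,2-dimethyl-2H-chromene-5,8-dione, via alkylidene trione 27 (not isolated)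
Conditions: ethylenediammonium diacetate (10 mol %), CH2Cl2, rt → 40 °C
Reagents that add atoms: none
Why: Knoevenagel condensation at the nucleophilic carbon beside the hydroxyl followed by oxa-6π electrocyclisation of the 1-oxatriene (formal [3+3] annulation) builds the 2,2-dimethyl-2H-pyran, the reversible ring closure favouring the para-quinone isomer.

Step 17
Reactants: 28 7-methoxy-2,2-dimethyl-2H-chromene-5,8-dione
Product: 29 7-hydroxy-2,2-dimethyl-2H-chromene-5,8-dione
Conditions: NaOH (aq), THF, 0 °C; then 1 M HCl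
Reagents that add atoms: sodium hydroxide, [Na+].[OH-]
Why: Hydroxide adds to the less hindered methoxy-bearing ring carbon and expels methoxide (vinylogous ester hydrolysis), freeing the hydroxyl beside the last open ring position.

Step 18
Reactants: 29 7-hydroxy-2,2-dimethyl-2H-chromene-5,8-dione; 18 prenyl bromide
Product: 30 7-hydroxy-2,2-dimethyl-6-(3-methylbut-2-en-1-yl)-2H-chromene-5,8-dione
Conditions: LiH, DMSO, rt; prenyl bromide, rt
Reagents that add atoms: none
Why: C-Alkylation of the ambident hydroxyquinone anion at the carbon between carbonyl and hydroxyl by the allylic bromide, the classical route to prenylated hydroxyquinones, installs the prenyl group, with O-alkylation as the expected competitor.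

Step 19
Reactants: 23 1-(tert-butyldimethylsilyloxy)-7-[(4-methoxybenzyl)oxy]-5,5-dimethyl-3-(3-methylbut-2-en-1-yl)-2-oxo-4-oxatricyclo[4.3.1.0(3,7)]dec-8-ene-8-carboxylic acid; 30 7-hydroxy-2,2-dimethyl-6-(3-methylbut-2-en-1-yl)-2H-chromene-5,8-dione
Product: 32 quinonyl ester of acid 23 with the 7-oxygen of 30, via acid chloride 31 (not isolated)
Conditions: 1-chloro-N,N,2-trimethylprop-1-en-1-amine, CH2Cl2, 0 °C; then 30, Et3N, DMAP (cat.), 0 °C
Reagents that add atoms: none
Why: Acid chloride formation under neutral conditions with the alpha-chloroenamine followed by O-acylation of the acidic hydroxyquinone (esterification) joins the two fragments at the quinone oxygen that becomes the lactone oxygen.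

Step 20
Reactants: 32 quinonyl ester of acid 23 with the 7-oxygen of 30
Product: 33 quinonyl ester with free bridgehead hydroxyl
Conditions: DDQ, CH2Cl2/pH 7 phosphate buffer, 0 °C
Reagents that add atoms: none
Why: Oxidative cleavage of the 4-methoxybenzyl ether by DDQ frees the bridgehead tertiary alcohol under near-neutral conditions that should spare the silyl ether, the alkenes and the activated ester and avoid base-induced retro-aldol opening.

Step 21
Reactants: 33 quinonyl ester with free bridgehead hydroxyl
Product: 34 tert-butyldimethylsilyl ether of the target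
Conditions: camphorsulfonic acid (10 mol %), 4 Å molecular sieves, CH2Cl2, 0 °C → rt
Reagents that add atoms: none
Why: Acid-catalysed intramolecular oxa-Michael addition (6-exo-trig) of the bridgehead hydroxyl to the acyloxy-bearing quinone carbon closes the 1,3-dioxin-4-one, and because the addition and the enol–keto tautomerisation are reversible the spiro carbon and the adjacent CH(prenyl) centre are expected to settle under thermodynamic control in the arrangement of the natural product.

Step 22
Reactants: 34 tert-butyldimethylsilyl ether of the target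
Product: 35 CNP0222516.1
Conditions: HF·pyridine, THF, 0 °C → rt
Reagents that add atoms: none
Why: Cleavage of the bridgehead silyl ether with HF·pyridine (fluoride desilylation under weakly acidic conditions) liberates the tertiary alpha-ketol without base, which could induce ketol rearrangement or opening of the acylal.

**Compound list**

1 | ethyl 1,4-dioxaspiro[4.5]decane-8-carboxylate | CCOC(=O)C1CCC2(CC1)OCCO2 | starting material
2 | 2-(1,4-dioxaspiro[4.5]decan-8-yl)propan-2-ol (ketal alcohol) | CC(C)(O)C1CCC2(CC1)OCCO2 | intermediate (not isolated)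
3 | 4-(2-hydroxypropan-2-yl)cyclohexan-1-one | CC(C)(O)C1CCC(=O)CC1 | intermediate
4 | 4-[2-(triethylsilyloxy)propan-2-yl]cyclohexan-1-one | CC[Si](CC)(CC)OC(C)(C)C1CCC(=O)CC1 | intermediate
5 | (4R)-4-[2-(triethylsilyloxy)propan-2-yl]-1-(trimethylsilyloxy)cyclohex-1-ene | C[Si](C)(C)OC1=CC[C@H](C(C)(C)O[Si](CC)(CC)CC)CC1 | intermediate
6 | (4R)-4-[2-(triethylsilyloxy)propan-2-yl]cyclohex-2-en-1-one | O=C1C=C[C@H](C(C)(C)O[Si](CC)(CC)CC)CC1 | intermediate
7 | (3R,4S)-3-(phenylsulfanyl)-4-[2-(triethylsilyloxy)propan-2-yl]cyclohexan-1-one (trans) | O=C1C[C@@H](Sc2ccccc2)[C@H](C(C)(C)O[Si](CC)(CC)CC)CC1 | intermediate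
8 | (4S)-3-chloro-3-(phenylsulfanyl)-4-[2-(triethylsilyloxy)propan-2-yl]cyclohexan-1-one (alpha-chloro sulfide, C3 mixture) | O=C1CC(Cl)(Sc2ccccc2)[C@H](C(C)(C)O[Si](CC)(CC)CC)CC1 | intermediate (not isolated)
9 | (4S)-3-(phenylsulfanyl)-4-[2-(triethylsilyloxy)propan-2-yl]cyclohex-2-en-1-one | O=C1C=C(Sc2ccccc2)[C@H](C(C)(C)O[Si](CC)(CC)CC)CC1 | intermediate
10 | 4-methoxybenzyl alcohol | COc1ccc(CO)cc1 | starting material
11 | (4R)-3-[(4-methoxybenzyl)oxy]-4-[2-(triethylsilyloxy)propan-2-yl]cyclohex-2-en-1-one | O=C1C=C(OCc2ccc(OC)cc2)[C@H](C(C)(C)O[Si](CC)(CC)CC)CC1 | intermediate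
12 | potassium (5R)-4-[(4-methoxybenzyl)oxy]-2-oxo-5-[2-(triethylsilyloxy)propan-2-yl]cyclohex-3-en-1-olate (C1 mixture) | O=C1C=C(OCc2ccc(OC)cc2)[C@H](C(C)(C)O[Si](CC)(CC)CC)CC1[O-].[K+] | intermediate (not isolated)
13 | (4R)-6-(tert-butyldimethylsilyloxy)-3-[(4-methoxybenzyl)oxy]-4-[2-(triethylsilyloxy)propan-2-yl]cyclohex-2-en-1-one (C6 mixture) | O=C1C=C(OCc2ccc(OC)cc2)[C@H](C(C)(C)O[Si](CC)(CC)CC)CC1O[Si](C)(C)C(C)(C)C | intermediate
14 | (5R)-1-(tert-butyldimethylsilyloxy)-4-[(4-methoxybenzyl)oxy]-5-[2-(triethylsilyloxy)propan-2-yl]-2-(trimethylsilyloxy)cyclohexa-1,3-diene | CC(C)(O[Si](CC)(CC)CC)[C@@H]1CC(O[Si](C)(C)C(C)(C)C)=C(O[Si](C)(C)C)C=C1OCc2ccc(OC)cc2 | intermediate (key-step precursor)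
15 | methyl propiolate | C#CC(=O)OC | starting material
16 | methyl 4-(tert-butyldimethylsilyloxy)-1-[(4-methoxybenzyl)oxy]-7-[2-(triethylsilyloxy)propan-2-yl]-5-(trimethylsilyloxy)bicyclo[2.2.2]octa-2,5-diene-2-carboxylate (C7 side chain on the side of the C5=C6 bridge) | COC(=O)C1=C[C@]3(O[Si](C)(C)C(C)(C)C)C[C@@H](C(C)(C)O[Si](CC)(CC)CC)[C@@]1(OCc2ccc(OC)cc2)C=C3O[Si](C)(C)C | intermediate (not isolated)
17 | methyl 4-(tert-butyldimethylsilyloxy)-1-[(4-methoxybenzyl)oxy]-5-oxo-7-[2-(triethylsilyloxy)propan-2-yl]bicyclo[2.2.2]oct-2-ene-2-carboxylate (C7 side chain on the side of the C5–C6 ketone bridge) | COC(=O)C1=C[C@]3(O[Si](C)(C)C(C)(C)C)C[C@@H](C(C)(C)O[Si](CC)(CC)CC)[C@@]1(OCc2ccc(OC)cc2)CC3=O | intermediate (key-step product)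
18 | prenyl bromide (1-bromo-3-methylbut-2-ene) | CC(C)=CCBr | starting material
19 | methyl 4-(tert-butyldimethylsilyloxy)-1-[(4-methoxybenzyl)oxy]-6-(3-methylbut-2-en-1-yl)-5-oxo-7-[2-(triethylsilyloxy)propan-2-yl]bicyclo[2.2.2]oct-2-ene-2-carboxylate (prenyl on the face of the C2=C3 bridge) | COC(=O)C1=C[C@]3(O[Si](C)(C)C(C)(C)C)C[C@@H](C(C)(C)O[Si](CC)(CC)CC)[C@@]1(OCc2ccc(OC)cc2)[C@H](CC=C(C)C)C3=O | intermediate
20 | methyl 4-(tert-butyldimethylsilyloxy)-7-(2-hydroxypropan-2-yl)-1-[(4-methoxybenzyl)oxy]-6-(3-methylbut-2-en-1-yl)-5-oxobicyclo[2.2.2]oct-2-ene-2-carboxylate | COC(=O)C1=C[C@]3(O[Si](C)(C)C(C)(C)C)C[C@@H](C(C)(C)O)[C@@]1(OCc2ccc(OC)cc2)[C@H](CC=C(C)C)C3=O | intermediate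
21 | potassium alkoxide of the 6-bromo derivative of 20 (bromine on the face of the C2=C3 bridge) | COC(=O)C1=C[C@]3(O[Si](C)(C)C(C)(C)C)C[C@@H](C(C)(C)[O-])[C@@]1(OCc2ccc(OC)cc2)[C@@](Br)(CC=C(C)C)C3=O.[K+] | intermediate (not isolated)
22 | methyl 1-(tert-butyldimethylsilyloxy)-7-[(4-methoxybenzyl)oxy]-5,5-dimethyl-3-(3-methylbut-2-en-1-yl)-2-oxo-4-oxatricyclo[4.3.1.0(3,7)]dec-8-ene-8-carboxylate | COC(=O)C1=C[C@]3(O[Si](C)(C)C(C)(C)C)C[C@H]4C(C)(C)O[C@@](CC=C(C)C)(C3=O)[C@@]14OCc2ccc(OC)cc2 | intermediate
23 | 1-(tert-butyldimethylsilyloxy)-7-[(4-methoxybenzyl)oxy]-5,5-dimethyl-3-(3-methylbut-2-en-1-yl)-2-oxo-4-oxatricyclo[4.3.1.0(3,7)]dec-8-ene-8-carboxylic acid | OC(=O)C1=C[C@]3(O[Si](C)(C)C(C)(C)C)C[C@H]4C(C)(C)O[C@@](CC=C(C)C)(C3=O)[C@@]14OCc2ccc(OC)cc2 | intermediate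
24 | 2,6-dimethoxy-1,4-benzoquinone | COC1=CC(=O)C=C(OC)C1=O | starting material
25 | 2-hydroxy-6-methoxy-1,4-benzoquinone | COC1=CC(=O)C=C(O)C1=O | intermediate
26 | 3-methylbut-2-enal | CC(C)=CC=O | starting material
27 | 6-methoxy-3-(3-methylbut-2-en-1-ylidene)cyclohex-5-ene-1,2,4-trione (alkylidene trione) | COC1=CC(=O)C(=CC=C(C)C)C(=O)C1=O | intermediate (not isolated)
28 | 7-methoxy-2,2-dimethyl-2H-chromene-5,8-dione | COC1=CC(=O)C2=C(OC(C)(C)C=C2)C1=O | intermediate
29 | 7-hydroxy-2,2-dimethyl-2H-chromene-5,8-dione | OC1=CC(=O)C2=C(OC(C)(C)C=C2)C1=O | intermediate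
30 | 7-hydroxy-2,2-dimethyl-6-(3-methylbut-2-en-1-yl)-2H-chromene-5,8-dione | CC(C)=CCC1=C(O)C(=O)C2=C(C=CC(C)(C)O2)C1=O | intermediate
31 | acid chloride of 23 | ClC(=O)C1=C[C@]3(O[Si](C)(C)C(C)(C)C)C[C@H]4C(C)(C)O[C@@](CC=C(C)C)(C3=O)[C@@]14OCc2ccc(OC)cc2 | intermediate (not isolated)
32 | 2,2-dimethyl-6-(3-methylbut-2-en-1-yl)-5,8-dioxo-2H-chromen-7-yl ester of acid 23 | CC(C)=CCC5=C(OC(=O)C1=C[C@]3(O[Si](C)(C)C(C)(C)C)C[C@H]4C(C)(C)O[C@@](CC=C(C)C)(C3=O)[C@@]14OCc2ccc(OC)cc2)C(=O)C6=C(C=CC(C)(C)O6)C5=O | intermediate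
33 | ester 32 with the bridgehead 4-methoxybenzyl ether replaced by hydroxyl | CC(C)=CCC5=C(OC(=O)C1=C[C@]3(O[Si](C)(C)C(C)(C)C)C[C@H]4C(C)(C)O[C@@](CC=C(C)C)(C3=O)[C@@]14O)C(=O)C6=C(C=CC(C)(C)O6)C5=O | intermediate
34 | target with the carbinol-bridgehead hydroxyl as tert-butyldimethylsilyl ether | CC(C)=CC[C@H]1C(=O)C2=C(OC(C)(C)C=C2)C(=O)[C@@]12OC(=O)C1=C[C@]3(O[Si](C)(C)C(C)(C)C)C[C@H]4C(C)(C)O[C@@](CC=C(C)C)(C3=O)[C@@]14O2 | intermediate
35 | CNP0222516.1 | CC(C)=CC[C@H]1C(=O)C2=C(OC(C)(C)C=C2)C(=O)[C@@]12OC(=O)C1=C[C@]3(O)C[C@H]4C(C)(C)O[C@@](CC=C(C)C)(C3=O)[C@@]14O2 | target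

**Step count and risks**

Total: 22 steps. Longest linear sequence: 18 steps (steps 1–14, then 19–22, from compound 1). The quinone 30 is made in 4 steps (15–18) and joined in step 19.

Most likely to fail:

1. Step 13 (bromination and ether closure at the fully substituted carbon). The alkoxide may remove a proton from the prenyl methylene and eliminate bromide to a dienone instead of substituting, or bromine may enter on the blocked face so that no backside path exists. The fallback avoids any tertiary halide. It sets out from 20: KN(SiMe3)2 (2.1 equiv) and TMSCl give the bis(trimethylsilyl) derivative F1 (silyl enol ether of the ketone, silyl ether of the carbinol). Treatment with PhI(OAc)2 and BF3·OEt2 in CH2Cl2 at −78 °C then inverts the polarity of the enol (trivalent iodine bound to the enol oxygen), and the silyl ether oxygen attacks the still trigonal carbon from the saturated-bridge side. This returns to the route at 22.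

2. Step 21 (spiro ring closure). The reversible conjugate addition may give the wrong epimer at the spiro carbon or at the CH(prenyl) carbon. The activated quinonyl ester may also be lost by acyl transfer, or the free bridgehead beta-hydroxy ketone may open by retro-aldol cleavage. The fallback builds both C–O bonds of the spiro carbon by acetal exchange instead. It sets out from 23 and 30: DDQ converts 23 into the hydroxy acid F2, and trimethylsilyldiazomethane converts 30 into the methoxyquinone F3. F2 and F3 are then condensed with camphorsulfonic acid in benzene over 4 Å molecular sieves with removal of methanol, in the way beta-hydroxy acids and enol ethers give 1,3-dioxan-4-ones. This returns at 34.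

3. Step 10 (cycloaddition). Bonding at the hindered alkoxy terminus may be slow enough that silyl-transfer Michael addition competes, facial or regiochemical control may be incomplete, or the adduct may lose its saturated bridge by retro-[4+2] aromatisation before hydrolysis. The fallback uses an alkene dienophile whose adduct cannot aromatise. It sets out from 14: methyl 2-chloroacrylate gives the cycloadduct F4 with the same bond pattern, mild acid hydrolysis gives the chloro keto ester F5, and DBU in toluene eliminates HCl to restore the alkene bridge. This returns at 17.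

**Further compounds**

F1 | step 13 | methyl 4-(tert-butyldimethylsilyloxy)-1-[(4-methoxybenzyl)oxy]-6-(3-methylbut-2-en-1-yl)-5-(trimethylsilyloxy)-7-[2-(trimethylsilyloxy)propan-2-yl]bicyclo[2.2.2]octa-2,5-diene-2-carboxylate | COC(=O)C1=C[C@]3(O[Si](C)(C)C(C)(C)C)C[C@@H](C(C)(C)O[Si](C)(C)C)[C@@]1(OCc2ccc(OC)cc2)C(CC=C(C)C)=C3O[Si](C)(C)C
F2 | step 21 | 1-(tert-butyldimethylsilyloxy)-7-hydroxy-5,5-dimethyl-3-(3-methylbut-2-en-1-yl)-2-oxo-4-oxatricyclo[4.3.1.0(3,7)]dec-8-ene-8-carboxylic acid | OC(=O)C1=C[C@]3(O[Si](C)(C)C(C)(C)C)C[C@H]4C(C)(C)O[C@@](CC=C(C)C)(C3=O)[C@@]14O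
F3 | step 21 | 7-methoxy-2,2-dimethyl-6-(3-methylbut-2-en-1-yl)-2H-chromene-5,8-dione | COC1=C(CC=C(C)C)C(=O)C2=C(OC(C)(C)C=C2)C1=O
F4 | step 10 | methyl 4-(tert-butyldimethylsilyloxy)-2-chloro-1-[(4-methoxybenzyl)oxy]-7-[2-(triethylsilyloxy)propan-2-yl]-5-(trimethylsilyloxy)bicyclo[2.2.2]oct-5-ene-2-carboxylate (C2 mixture) | COC(=O)C1(Cl)C[C@]3(O[Si](C)(C)C(C)(C)C)C[C@@H](C(C)(C)O[Si](CC)(CC)CC)[C@@]1(OCc2ccc(OC)cc2)C=C3O[Si](C)(C)C
F5 | step 10 | methyl 4-(tert-butyldimethylsilyloxy)-2-chloro-1-[(4-methoxybenzyl)oxy]-5-oxo-7-[2-(triethylsilyloxy)propan-2-yl]bicyclo[2.2.2]octane-2-carboxylate (C2 mixture) | COC(=O)C1(Cl)C[C@]3(O[Si](C)(C)C(C)(C)C)C[C@@H](C(C)(C)O[Si](CC)(CC)CC)[C@@]1(OCc2ccc(OC)cc2)CC3=O
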